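**Retrosynthetic overview**
- Feature used: each prenyl CH2 is bonded to an aromatic carbon ortho to a phenolic oxygen. C8 lies next to O7 on ring A and C5' lies next to O4' on ring B, so both aryl–CH2 bonds can be delivered from those oxygens.
- Key disconnection: the C8–CH2 and C5'–CH2 bonds are cut together. This leads back to the 7,4'-bis(1,1-dimethylallyl) ether of 3,5,3'-tri-O-MOM-quercetin (twofold aromatic Claisen shift with allylic inversion).
- The two tertiary allyl ethers come from the 7,4'-diol by copper-catalysed 1,1-dimethylpropargylation followed by semi-hydrogenation.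
- The 7,4'-diol is singled out from quercetin through its pentaacetate. The 7- and 4'-acetates are exchanged for benzyl, the other three positions are switched from acetate to MOM, and the benzyl groups are removed by hydrogenolysis.
- No ring is formed at any stage, because rings A, C and B all arrive with quercetin. The last step removes the three MOM groups.

Key step: step 8

Remark: the target has no stereocentre and both alkenes end in CMe2, so no configuration has to be set. Direct twofold alkylation of unprotected quercetin is not relied on, because O3 competes with O7 and O4'.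

**Route**

Step 1
Reactants: 1 quercetin; 2 acetic anhydride
Product: 3 quercetin 3,5,7,3',4'-pentaacetate
Conditions: Ac2O (excess), pyridine, DMAP (cat.), rt to 80 °C
Reagents that add atoms: acetic anhydride CC(=O)OC(C)=O
Why: Exhaustive pyridine-promoted O-acylation esterifies all five hydroxyls of a flavonol on warming, including the chelated 5-OH.

Step 2
Reactants: 3 quercetin pentaacetate; 4 benzyl bromide
Product: 5 3,5,3'-tri-O-acetyl-7,4'-di-O-benzylquercetin
Conditions: BnBr (2.3 equiv), K2CO3 (anhydrous), acetone, reflux
Reagents that add atoms: benzyl bromide BrCc1ccccc1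
Why: This is a selective alkylative deacylation coupled to a Williamson etherification, in which carbonate first cleaves the 7- and 4'-acetates (esters of the two most acidic hydroxyls, whose phenoxides are conjugated with C4=O) and each phenoxide is benzylated as it forms while the 3-, 5- and 3'-acetates stay in place.

Step 3
Reactants: 5 3,5,3'-tri-O-acetyl-7,4'-di-O-benzylquercetin
Product: 6 7,4'-di-O-benzylquercetin
Conditions: aq. HCl (cat.), MeOH–THF, reflux
Reagents that add atoms: none
Why: Acid-catalysed transesterification (methanolysis) removes the aryl and enol acetates, leaves benzyl aryl ethers untouched, and avoids the air oxidation that free flavonols suffer in base.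

Step 4
Reactants: 6 7,4'-di-O-benzylquercetin; 7 chloromethyl methyl ether
Product: 8 7,4'-bis(benzyloxy)-3,5,3'-tris(methoxymethoxy)flavone
Conditions: NaH (4.5 equiv), MOMCl (4.5 equiv), DMF, 0 °C to rt
Reagents that add atoms: chloromethyl methyl ether COCCl
Why: In this Williamson-type O-alkylation of the sodium phenoxides, full deprotonation with NaH breaks the O5–H···O=C4 hydrogen bond, so the sluggish 5-OH is capped together with 3-OH and 3'-OH.

Step 5
Reactants: 8 7,4'-bis(benzyloxy)-3,5,3'-tris(methoxymethoxy)flavone
Product: 9 7,4'-dihydroxy-3,5,3'-tris(methoxymethoxy)flavone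
Conditions: H2 (1 atm), 10% Pd/C, NaHCO3 (solid), EtOAc–THF, rt
Reagents that add atoms: none
Why: Catalytic hydrogenolysis cleaves the benzyl aryl ethers, while the MOM acetals and the tetrasubstituted C2=C3 bond of the chromone are inert at 1 atm and the solid bicarbonate buffers any acid from the catalyst.

Step 6
Reactants: 9 7,4'-dihydroxy-3,5,3'-tris(methoxymethoxy)flavone; 10 3-chloro-3-methylbut-1-yne
Product: 11 3,5,3'-tris(methoxymethoxy)-7,4'-bis(2-methylbut-3-yn-2-yloxy)flavone
Conditions: 10 (3 equiv), DBU (3 equiv), CuCl2·2H2O (2 mol %), MeCN, 0 °C to rt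
Reagents that add atoms: 3-chloro-3-methylbut-1-yne C#CC(C)(C)Cl
Why: Copper-catalysed propargylic etherification runs through a copper-bound allenylidene-type electrophile, so it builds hindered tertiary aryl ethers at low temperature and works best with acidic phenols such as 7-OH and 4'-OH.

Step 7
Reactants: 11 3,5,3'-tris(methoxymethoxy)-7,4'-bis(2-methylbut-3-yn-2-yloxy)flavone
Product: 12 3,5,3'-tris(methoxymethoxy)-7,4'-bis(2-methylbut-3-en-2-yloxy)flavone
Conditions: H2 (1 atm, uptake monitored), 5% Pd/CaCO3 poisoned with Pb(OAc)2, quinoline, EtOAc, rt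
Reagents that add atoms: none
Why: Lindlar semi-hydrogenation stops both terminal alkynes at the vinyl stage because the poisoned surface binds the alkene too weakly for further reduction, and at room temperature neither propargyl nor allyl ether rearranges.

Step 8
Reactants: 12 3,5,3'-tris(methoxymethoxy)-7,4'-bis(2-methylbut-3-en-2-yloxy)flavone
Product: 14 3,5,3'-tri-O-methoxymethyl broussonol D, via bis(ortho-dienone) 13 (not isolated)
Conditions: PhNEt2, 130 °C, Ar
Reagents that add atoms: none
Why: Each aryl 1,1-dimethylallyl ether undergoes a concerted chair-like aromatic Claisen [3,3] shift in which the O–CMe2 bond breaks while the vinyl CH2 terminus bonds to the ortho carbon, giving ortho-dienones (drawn together as 13, although the two shifts are independent events) that enolise irreversibly to the phenols of 14, and the allylic transposition turns the tertiary ether into the linear 3-methylbut-2-enyl chain. This is the established thermal rearrangement of reverse-prenyl aryl ethers of coumarins, chromones, flavonoids and xanthones, which needs only about 110–140 °C because the gem-dimethyl group weakens the C–O bond. No ring is closed and no stereocentre survives, since the sp3 carbons C8 and C5' of 13 become planar again on tautomerisation. On ring B only C5' carries hydrogen, and a shift to the oxygenated C3' would give a blocked dienone that can only revert, so the material funnels to C5'. On ring A the shift must reach C8 and not C6, which is secured by three factors: C7–C8 adjoins the ring fusion and has the higher double-bond character in benzopyranones (the bias that sends 7-allyloxy-coumarins and -chromones to C8), capping O5 removes the O5–H···O=C4 chelate that would localise a C6=C7 bond, and the 5-OMOM group crowds C6. The weakly basic solvent suppresses acid-catalysed ionisation of the tertiary ethers and spares the MOM acetals and the new alkenes.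

Step 9
Reactants: 14 3,5,3'-tri-O-methoxymethyl broussonol D
Product: 15 broussonol D
Conditions: 1 M HCl in MeOH, 40 °C, Ar, stopped as soon as the last MOM group is gone
Reagents that add atoms: none
Why: Acid-catalysed acetal exchange with methanol cleaves aryl MOM ethers, fastest at O3 and O5 next to C4=O, under dilute conditions routinely tolerated by ortho-prenylphenols.

**Compound list**
1 | quercetin | O=c1c(O)c(-c2ccc(O)c(O)c2)oc2cc(O)cc(O)c12 | starting material
2 | acetic anhydride | CC(=O)OC(C)=O | starting material
3 | quercetin 3,5,7,3',4'-pentaacetate | CC(=O)Oc1cc(OC(C)=O)c2c(=O)c(OC(C)=O)c(-c3ccc(OC(C)=O)c(OC(C)=O)c3)oc2c1 | intermediate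
4 | benzyl bromide | BrCc1ccccc1 | starting material
5 | 3,5,3'-tri-O-acetyl-7,4'-di-O-benzylquercetin | CC(=O)Oc1cc(-c2oc3cc(OCc4ccccc4)cc(OC(C)=O)c3c(=O)c2OC(C)=O)ccc1OCc1ccccc1 | intermediate
6 | 7,4'-di-O-benzylquercetin | O=c1c(O)c(-c2ccc(OCc3ccccc3)c(O)c2)oc2cc(OCc3ccccc3)cc(O)c12 | intermediate
7 | chloromethyl methyl ether | COCCl | starting material
8 | 7,4'-bis(benzyloxy)-3,5,3'-tris(methoxymethoxy)flavone | COCOc1cc(-c2oc3cc(OCc4ccccc4)cc(OCOC)c3c(=O)c2OCOC)ccc1OCc1ccccc1 | intermediate
9 | 7,4'-dihydroxy-3,5,3'-tris(methoxymethoxy)flavone | COCOc1cc(-c2oc3cc(O)cc(OCOC)c3c(=O)c2OCOC)ccc1O | intermediate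
10 | 3-chloro-3-methylbut-1-yne | C#CC(C)(C)Cl | starting material
11 | 3,5,3'-tris(methoxymethoxy)-7,4'-bis(2-methylbut-3-yn-2-yloxy)flavone | C#CC(C)(C)Oc1ccc(-c2oc3cc(OC(C)(C)C#C)cc(OCOC)c3c(=O)c2OCOC)cc1OCOC | intermediate
12 | 3,5,3'-tris(methoxymethoxy)-7,4'-bis(2-methylbut-3-en-2-yloxy)flavone | C=CC(C)(C)Oc1ccc(-c2oc3cc(OC(C)(C)C=C)cc(OCOC)c3c(=O)c2OCOC)cc1OCOC | intermediate
13 | bis(ortho-dienone): 8H-7-oxo ring A and 5'H-4'-oxo ring B, each carrying the new prenyl group on its sp3 carbon (configuration at C8 and C5' undefined, transient) | CC(C)=CCC1C=C(C2=C(OCOC)C(=O)C3=C(O2)C(CC=C(C)C)C(=O)C=C3OCOC)C=C(OCOC)C1=O | intermediate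
14 | 3,5,3'-tri-O-methoxymethyl broussonol D | CC(C)=CCc1cc(-c2oc3c(CC=C(C)C)c(O)cc(OCOC)c3c(=O)c2OCOC)cc(OCOC)c1O | intermediate
15 | broussonol D (8,5'-diprenylquercetin) | CC(C)=CCc1cc(-c2oc3c(CC=C(C)C)c(O)cc(O)c3c(=O)c2O)cc(O)c1O | target

**Step count**
Total step count: 9. Longest linear sequence: 9 steps, from quercetin.

**Steps most likely to fail**

1. Step 8.
- What may go wrong: the ring-A allyl unit may migrate to C6 in competition with C8. The tertiary C–O bonds may also break heterolytically, with loss of the C5 unit by elimination, before the sigmatropic shift takes place.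
- Fallback, setting out from 9: both phenols are O-allylated (allyl bromide, K2CO3, DMF) to give 7,4'-bis(allyloxy)-3,5,3'-tris(methoxymethoxy)flavone F1.
- Its primary ethers cannot ionise, and the C8 preference of 7-allyloxybenzopyranones is the most firmly documented case. Thermal Claisen rearrangement (PhNEt2, 190 °C) should therefore give 8,5'-diallyl-7,4'-dihydroxy-3,5,3'-tris(methoxymethoxy)flavone F2.
- Olefin cross-metathesis of F2 with excess 2-methylbut-2-ene (second-generation Grubbs catalyst, CH2Cl2, 40 °C) converts both allyl groups into prenyl groups. The fallback rejoins the route at 14.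

2. Step 9.
- What may go wrong: acid may promote addition of the neighbouring 7-OH and 4'-OH across the prenyl double bonds (chroman ring closure), or solvolysis of the alkenes, in competition with acetal cleavage.
- Fallback, setting out from 5: the acetals are given up for base-labile esters, so that no acid ever meets the prenylphenols. Hydrogenolysis (H2, Pd/C, EtOAc) gives 3,5,3'-tri-O-acetylquercetin F3.
- Etherification of F3 with 10 (DBU, CuCl2·2H2O, MeCN, 0 °C) gives 3,5,3'-triacetoxy-7,4'-bis(2-methylbut-3-yn-2-yloxy)flavone F4.
- Semi-hydrogenation of F4 over Pd/CaCO3 poisoned with Pb(OAc)2 gives 3,5,3'-triacetoxy-7,4'-bis(2-methylbut-3-en-2-yloxy)flavone F5.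
- Heating F5 (PhNEt2, 130 °C) gives 3,5,3'-tri-O-acetyl broussonol D F6.
- Methanolysis of F6 (K2CO3, MeOH, 0 °C, Ar, then dilute citric acid) rejoins the route at 15.
- This line is held in reserve because aryl acetates can wander between oxygens under DBU.

3. Step 6.
- What may go wrong: etherification may stay incomplete at the crowded O4' next to the 3'-OMOM group. The tertiary chloride may also be consumed by base-induced elimination.
- Fallback, setting out from 9: the tertiary allyl ethers are installed directly by Tsuji–Trost O-allylation. The reagent, tert-butyl 2-methylbut-3-en-2-yl carbonate F7, is made from 2-methylbut-3-en-2-ol (n-BuLi, then Boc2O, THF).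
- Treating 9 with F7 and Pd(PPh3)4 in THF at 0–5 °C generates a 1,1-dimethyl-π-allyl complex of divalent palladium. The phenoxides attack it under kinetic control at the more substituted terminus.
- The fallback rejoins the route at 12, so steps 6 and 7 are both bypassed.

**Further compounds**
F1 | step 8 | 7,4'-bis(allyloxy)-3,5,3'-tris(methoxymethoxy)flavone | C=CCOc1ccc(-c2oc3cc(OCC=C)cc(OCOC)c3c(=O)c2OCOC)cc1OCOC
F2 | step 8 | 8,5'-diallyl-7,4'-dihydroxy-3,5,3'-tris(methoxymethoxy)flavone | C=CCc1cc(-c2oc3c(CC=C)c(O)cc(OCOC)c3c(=O)c2OCOC)cc(OCOC)c1O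
F3 | step 9 | 3,5,3'-tri-O-acetylquercetin | CC(=O)Oc1cc(-c2oc3cc(O)cc(OC(C)=O)c3c(=O)c2OC(C)=O)ccc1O
F4 | step 9 | 3,5,3'-triacetoxy-7,4'-bis(2-methylbut-3-yn-2-yloxy)flavone | C#CC(C)(C)Oc1ccc(-c2oc3cc(OC(C)(C)C#C)cc(OC(C)=O)c3c(=O)c2OC(C)=O)cc1OC(C)=O
F5 | step 9 | 3,5,3'-triacetoxy-7,4'-bis(2-methylbut-3-en-2-yloxy)flavone | C=CC(C)(C)Oc1ccc(-c2oc3cc(OC(C)(C)C=C)cc(OC(C)=O)c3c(=O)c2OC(C)=O)cc1OC(C)=O
F6 | step 9 | 3,5,3'-tri-O-acetyl broussonol D | CC(C)=CCc1cc(-c2oc3c(CC=C(C)C)c(O)cc(OC(C)=O)c3c(=O)c2OC(C)=O)cc(OC(C)=O)c1O
F7 | step 6 | tert-butyl 2-methylbut-3-en-2-yl carbonate | C=CC(C)(C)OC(=O)OC(C)(C)C
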